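Counted as fractions of the substrate charged, the last readings put 91.5 % in side product in theta, 87.4 % in delta and 82.9 % in epsilon, and beside it stand single, double and triple product.

| flask | substrate | partner | temperature | remark | time |
|---|---|---|---|---|---|
| theta | 0.30 M | 2 equiv | 96 °C | run made earlier |  |
| epsilon | 0.30 M | 4.5 equiv | 110 °C | run made earlier |  |
| delta | 0.15 M | 3 equiv | 96 °C | run made earlier |  |
| violet | 0.30 M | 3.00 equiv | 115 °C |  | 12 min |
| red | 0.30 M | 3.00 equiv | 90 °C |  | 12 min |

| run | time / min | substrate / % | side product / % | double product / % | triple product / % | single product / % |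
|---|---|---|---|---|---|---|
| theta | 1.00 | 53.9 | 39.3 | 0.7 | 0.5 | 4.9 |
| theta | 1.33 | 44.7 | 49.3 | 0.3 | 0 | 5.3 |
| theta | 2.00 | 29.6 | 62.9 | 1.2 | 0 | 5.7 |
| theta | 3.00 | 17.1 | 76.0 | 1.8 | 1.1 | 4.4 |
| theta | 5.00 | 6.0 | 86.4 | 1.5 | 1.2 | 4.3 |
| theta | 8.00 | 1.7 | 90.7 | 1.6 | 3.1 | 3.7 |
| theta | 12.0 | 0.4 | 91.5 | 1.4 | 5.0 | 2.2 |
| epsilon | 0.500 | 25.7 | 60.1 | 1.9 | 1.5 | 10.7 |
| epsilon | 1.00 | 7.4 | 77.5 | 2.3 | 4.4 | 9.1 |
| epsilon | 2.00 | 0.8 | 82.0 | 1.2 | 8.8 | 5.9 |
| epsilon | 3.00 | 0.5 | 82.8 | 1.3 | 12.6 | 3.7 |
| epsilon | 4.00 | 0 | 82.9 | 0.7 | 14.3 | 2.1 |
| delta | 2.50 | 32.3 | 57.8 | 1.9 | 0.6 | 8.4 |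
| delta | 5.00 | 11.1 | 77.8 | 2.4 | 2.0 | 7.5 |
| delta | 8.00 | 2.9 | 84.1 | 2.7 | 3.3 | 5.6 |
| delta | 10.0 | 2.1 | 85.4 | 1.7 | 4.5 | 5.3 |
| delta | 12.0 | 0.7 | 87.4 | 2.0 | 5.9 | 4.8 |

(standard deviation of a reading: 0.3 percentage points)

- percentages count the substrate that a species holds: one side product counts as two

- which of these there is most of at the end, counted by the substrate in it, violet (triple product / single product / side product / double product)
- which of these there is most of at the end, counted by the substrate in it, red (triple product / single product / side product / double product)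
- the largest of these amounts at the end, in percent of the substrate charged, violet
- the largest of these amounts at the end, in percent of the substrate charged, red

Two of us read those amounts differently. The first reads heat: from theta at 96 °C to epsilon at 110 °C side product falls by 8.6 percentage points. Carried on from delta at that slope per degree, this gives 75.7 % in violet and 91.1 % in red, so violet should end lower than red.

The second reading, which I take, is partner. Theta and delta share one temperature and differ in substrate as well as partner, yet delta, with 3 equiv against 2 equiv, holds less side product. Take the fraction in single, double and triple product over the fraction in side product, and divide by the equivalents of partner. This gives 0.0470 per equivalent in theta, 0.0484 in delta and 0.0458 in epsilon, with a mean of 0.0471. I call this mean the leak per equivalent, a selectivity factor. The side fraction is then one over one plus leak times equivalents, so at 3.00 equiv I commit to 87.6 % in both violet and red.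

The forecast names side product for violet at 87.3 % and side product for red at 87.5 %, beside my 87.6 %, on the ground that “Selectivity therefore follows equivalents”.

The flasks give side product at 88.9 % in violet and side product at 86.6 % in red.

    substrate + partner → single product (k = 0.00750 M⁻¹ s⁻¹, Ea = 57.0 kJ mol⁻¹)
    partner + single product → double product (k = 0.00340 M⁻¹ s⁻¹, Ea = 57.0 kJ mol⁻¹)
    partner + double product → triple product (k = 0.00710 M⁻¹ s⁻¹, Ea = 85.0 kJ mol⁻¹)
    substrate + single product → side product (k = 0.210 M⁻¹ s⁻¹, Ea = 67.0 kJ mol⁻¹)
    partner → decomposition product (k = 7.60 × 10⁻⁶ s⁻¹, Ea = 115 kJ mol⁻¹)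
    (constants at 90 °C)

Violet ends above red, the reverse of the first reading's order. Yet the leak per equivalent parts slightly, to 0.0418 in violet and 0.0511 in red. Heat's reading has a region in triple product at 12.0 min: 11.1 % in violet against 8.35 % in red, though at 120 min the two stand at 11.1 % in violet and 13.4 % in red. At 0.284 min in violet, substrate takes single product 15 times as fast as partner does. There single product is made at 0.993 of the rate it is used, a quasi-steady state.

Violet's neighbour with 7.50 equiv of partner: the leak gives 73.9 % side product, and the flask gives 74.8 %.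

(All runs are simulated for an exercise; noise was put on by code.)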